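The numbers come from no measurement; no experiment stands behind them.

A pitfall in this flask is to read the rate constants as a race, with the hour choosing the answer.

    D + X ⇌ Z + E (K1 = 1.5, k1 = 0.93 M⁻¹ s⁻¹)
    E + X ⇌ Z + J (K2 = 0.19, k2 = 2.2 M⁻¹ s⁻¹)
    E ⇌ L (K3 = 0.63, k3 = 0.0014 s⁻¹)

D 0.050 M; X 0.0300 M; time 4.0 h

* at 4.0 h, what has stopped the reaction, if anything has (all of D has reacted / it is still moving / forward and back rates have come level / X has run out first)
* how much E there is at 4.0 h, in percent of the D charged
* how much L there is at 4.0 h, in percent of the D charged

- the reaction counts as stopped when no species that holds the D changes by six tenths of a point or more over the second half of the time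
- run time (flask): 4.0 h

X is charged below D, so X is the limiting reagent, and the charges allow at most 60.0% of E. But every step runs back. E and L relax together by their own step with a half-life of 0.0532 h, and D has a half-life of 0.41 min by the forward rate of the first step at the charges, both far shorter than the 4.0 h, so the hand reckoning treats the flask as at rest. E and L then stand in a constant ratio, and the first constant times one plus the third gives 2.44 for the pool constant, Z times E and L together over D times X.

Each X used gives one Z. With J neglected, Z squared equals the pool constant times D left times X left, so Z is 0.0225 M and E is 27.6%. Going round once more, J per E is the second constant times X left over Z, 0.0635. Each J holds two exchanges, so the reckoning lowers E to 25.6% and puts L at 16.1%.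

The forecast says forward and back rates have come level, with E at 26.2% and L at 16.5%, since “the flask is at full equilibrium with D still present”. Its E and its L stand above the hand values.

The simulation gives forward and back rates have come level, with E at 26.1% and L at 16.5%.

The readings of the flask at 4.00 h return a pool constant of 2.44. The pool exists through the reverse step, L to E: struck out, E falls from 26.1% to 0% and the ending changes. In the neighbour flask with 0.018 M of X, the same two rounds give Z of 0.0153 M, J per E of 0.0341 and E of 18.0%. The simulation of that flask gives E at 18.1% and L at 11.4%.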